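The butenolide (ring A) is disconnected at its enol-lactone bond O1–C5. Ring carbon C5 and the exocyclic CBr2 carbon are read as the two carbons of a 1-bromoalkyne, and O1 as the carboxyl oxygen of an open-chain 3-bromo-2-en-4-ynoic acid whose alkene holds the carboxyl and the alkyne cis and already carries the C4 bromine and the (R)-acetoxy centre at C1′. One silver-promoted NBS operation turns the silyl alkyne into the bromoalkyne and closes ring A 5-exo-dig with delivery of the second bromine, so lactone and dibromomethylidene unit arise together with no alkene-geometry issue. The tetrasubstituted alkene comes from an alkoxide-directed anti-carbomagnesiation of an enantioenriched diynol.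

Key step: step 6

Remark: ring A is numbered O1, C2 (C=O), C3 (side chain), C4 (Br), C5 (=CBr2), and the acetoxy-bearing side-chain carbon is C1′. The sense of induction in step 2 is assumed to follow that of simple alkyl alkynyl ketones.

Step 1
Reactants: 1 1,4-bis(trimethylsilyl)buta-1,3-diyne; 2 N-methoxy-N-methylbutanamide
Product: 4 8-(trimethylsilyl)octa-5,7-diyn-4-one, via lithium 4-(trimethylsilyl)buta-1,3-diynide 3 (not isolated)
Conditions: MeLi·LiBr (1.0 equiv), THF, rt; then 2, −78 → 0 °C; cold aq. NaHSO4 quench
Reagents that add atoms: none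
Why: Methyllithium removes one trimethylsilyl group selectively to give acetylide 3, and its acylation by the Weinreb amide stops at the ketone because the chelated tetrahedral adduct survives until the acidic quench (Weinreb ketone synthesis).

Step 2
Reactants: 4 8-(trimethylsilyl)octa-5,7-diyn-4-one
Product: 5 (4R)-8-(trimethylsilyl)octa-5,7-diyn-4-ol
Conditions: RuCl[(R,R)-TsDPEN](p-cymene) (1 mol%), i-PrOH, rt
Reagents that add atoms: none
Why: Noyori asymmetric transfer hydrogenation of an ynone, in which the alkynyl group acts as the π-substituent recognised by the arene ligand, so the (R,R)-catalyst should deliver hydride to the carbonyl face that gives the (4R)-carbinol, the only stereocentre of the route.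

Step 3
Reactants: 5 (4R)-8-(trimethylsilyl)octa-5,7-diyn-4-ol
Product: 7 (4R,5Z)-6-bromo-5-ethenyl-8-(trimethylsilyl)oct-5-en-7-yn-4-ol, via five-membered oxamagnesacycle 6 (not isolated)
Conditions: vinylmagnesium chloride (4 equiv), THF/toluene, 70 °C; then NBS, −40 → 0 °C; aq. NH4Cl
Reagents that add atoms: vinylmagnesium chloride C=C[Mg]Cl; N-bromosuccinimide O=C1CCC(=O)N1Br
Why: Alkoxide-directed anti-carbomagnesiation of a propargylic alcohol: the magnesium alkoxide delivers the vinyl group to the proximal alkyne carbon C5 and the metal ends on C6 inside oxamagnesacycle 6, so bromination of the C–Mg bond with retention should place bromine cis to the carbinol carbon and the silylalkynyl group cis to the vinyl group, while the stereocentre is untouched.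

Step 4
Reactants: 7 (4R,5Z)-6-bromo-5-ethenyl-8-(trimethylsilyl)oct-5-en-7-yn-4-ol
Product: 8 (4R,5Z)-6-bromo-5-ethenyl-8-(trimethylsilyl)oct-5-en-7-yn-4-yl acetate
Conditions: Ac2O, Et3N, DMAP (cat.), CH2Cl2, 0 °C → rt
Reagents that add atoms: acetic anhydride CC(=O)OC(C)=O
Why: DMAP-catalysed O-acylation of the secondary allylic alcohol, which proceeds with retention at C4 because no bond to the stereocentre is broken.

Step 5
Reactants: 8 (4R,5Z)-6-bromo-5-ethenyl-8-(trimethylsilyl)oct-5-en-7-yn-4-yl acetate
Product: 10 (2E)-2-[(1R)-1-acetoxybutyl]-3-bromo-5-(trimethylsilyl)pent-2-en-4-ynoic acid, via enal 9 (not isolated)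
Conditions: OsO4 (1 mol%), Oxone (4 equiv), DMF, rt
Reagents that add atoms: osmium tetroxide O=[Os](=O)(=O)=O; Oxone (potassium peroxymonosulfate) [K+].[O-]S(=O)(=O)OO
Why: Osmium tetroxide-catalysed oxidative cleavage with Oxone as terminal oxidant (an ozonolysis-type alkene-to-acid cleavage), in which the monosubstituted vinyl group should be osmylated in preference to the hindered, electron-poor bromoalkene and the alkynes, and aldehyde 9 is oxidised in the same flask to the acid.

Step 6
Reactants: 10 (2E)-2-[(1R)-1-acetoxybutyl]-3-bromo-5-(trimethylsilyl)pent-2-en-4-ynoic acid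
Product: 12 (1R)-1-[4-bromo-5-(dibromomethylidene)-2-oxo-2,5-dihydrofuran-3-yl]butyl acetate, via bromoalkyne acid 11 (not isolated)
Conditions: NBS (2.5 equiv), AgNO3 (20 mol%), acetone, 0 °C → rt, dark; then NaHCO3 (1.5 equiv)
Reagents that add atoms: N-bromosuccinimide O=C1CCC(=O)N1Br
Why: Silver acetylide formation with loss of the silyl group and bromination by NBS gives bromoalkyne 11; silver then activates this alkyne toward the cis-held carboxylate, which attacks the internal alkyne carbon anti to the metal, and the resulting vinylsilver is brominated by a second NBS (bromo-deargentation), so the O1–C5 bond and the CBr2 group form in one flask. The closest known reaction type is the halolactonisation of alkynoic and (Z)-2-en-4-ynoic acids, including 1-haloalkynoic acids that give dihalomethylidene enol lactones. Ring A closes in the 5-exo-dig mode. No stereocentre is created: C1′ is a spectator under these near-neutral, dark conditions, and the exocyclic alkene carries two bromines and therefore has no geometry to control. The step needs exo over 6-endo-dig closure (2-pyranone) and bromination over protonation of the vinylsilver; the first is secured by the alkene geometry fixed in step 3, by the exo preference of silver carboxylates and by the polarisation of a 1-bromoalkyne, which directs oxygen to the carbon remote from bromine, the second by excess NBS and the bicarbonate buffer.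

Compound list
1 | 1,4-bis(trimethylsilyl)buta-1,3-diyne | C[Si](C)(C)C#CC#C[Si](C)(C)C | starting material
2 | N-methoxy-N-methylbutanamide | CCCC(=O)N(C)OC | starting material
3 | lithium 4-(trimethylsilyl)buta-1,3-diynide | [Li]C#CC#C[Si](C)(C)C | intermediate (not isolated)
4 | 8-(trimethylsilyl)octa-5,7-diyn-4-one | CCCC(=O)C#CC#C[Si](C)(C)C | intermediate
5 | (4R)-8-(trimethylsilyl)octa-5,7-diyn-4-ol | CCC[C@@H](O)C#CC#C[Si](C)(C)C | intermediate
6 | (5R)-4-ethenyl-5-propyl-3-[(trimethylsilyl)ethynyl]-2,5-dihydro-1,2-oxamagnesole (five-membered oxamagnesacycle) | CCC[C@H]1O[Mg]C(C#C[Si](C)(C)C)=C1C=C | intermediate (not isolated)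
7 | (4R,5Z)-6-bromo-5-ethenyl-8-(trimethylsilyl)oct-5-en-7-yn-4-ol | CCC[C@@H](O)/C(C=C)=C(\Br)C#C[Si](C)(C)C | intermediate
8 | (4R,5Z)-6-bromo-5-ethenyl-8-(trimethylsilyl)oct-5-en-7-yn-4-yl acetate | CCC[C@@H](OC(C)=O)/C(C=C)=C(\Br)C#C[Si](C)(C)C | intermediate
9 | (2E)-2-[(1R)-1-acetoxybutyl]-3-bromo-5-(trimethylsilyl)pent-2-en-4-ynal | CCC[C@@H](OC(C)=O)/C(C=O)=C(\Br)C#C[Si](C)(C)C | intermediate (not isolated)
10 | (2E)-2-[(1R)-1-acetoxybutyl]-3-bromo-5-(trimethylsilyl)pent-2-en-4-ynoic acid | CCC[C@@H](OC(C)=O)/C(C(=O)O)=C(\Br)C#C[Si](C)(C)C | intermediate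
11 | (2E)-2-[(1R)-1-acetoxybutyl]-3,5-dibromopent-2-en-4-ynoic acid | CCC[C@@H](OC(C)=O)/C(C(=O)O)=C(\Br)C#CBr | intermediate (not isolated)
12 | (1R)-1-[4-bromo-5-(dibromomethylidene)-2-oxo-2,5-dihydrofuran-3-yl]butyl acetate | CCC[C@@H](OC(C)=O)C1=C(Br)C(=C(Br)Br)OC1=O | target

Total step count: 6. Longest linear sequence: 6 steps.

Steps most likely to fail

Step 3. The vinyl Grignard reagent may add without regiocontrol across the conjugated diyne (attack at the distal silylated alkyne or 1,4-type addition), or the diyne may oligomerise at the temperature the addition needs. The fallback carries only one alkyne through the carbomagnesiation and brings in the second by cross-coupling. It sets out from 2: lithium (trimethylsilyl)acetylide (ethynyltrimethylsilane, n-BuLi, THF, −78 °C) should give 1-(trimethylsilyl)hex-1-yn-3-one F1. Transfer hydrogenation as in step 2 should give (3R)-1-(trimethylsilyl)hex-1-yn-3-ol F2. Alkoxide-directed anti-addition of vinylmagnesium chloride, with magnesium ending alpha to silicon, and NBS trapping should give (1Z,3R)-1-bromo-2-ethenyl-1-(trimethylsilyl)hex-1-en-3-ol F3. Ipso-iododesilylation with NIS in MeCN should give, with retention, (1E,3R)-1-bromo-2-ethenyl-1-iodohex-1-en-3-ol F4. Sonogashira coupling at the more reactive C–I bond with ethynyltrimethylsilane [Pd(PPh3)2Cl2, CuI, Et3N] returns to the route at 7.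

Step 6. Ring closure may occur through the distal alkyne carbon (6-endo-dig, giving a 2-pyranone), or the vinylsilver intermediate may be protonated before the second bromine is delivered. The fallback separates C–Br bond formation from ring closure and sets out from 10. Bromoalkyne acid 11 is isolated (NBS 1.1 equiv, AgNO3 cat., acetone). Ag2CO3-catalysed cycloisomerisation (5-exo-dig anti-oxymetalation, then protonation) should give (1R)-1-[(5Z)-4-bromo-5-(bromomethylidene)-2-oxo-2,5-dihydrofuran-3-yl]butyl acetate F5. Addition of Br2 to the exocyclic enol double bond should give (1R)-1-[4,5-dibromo-5-(dibromomethyl)-2-oxo-2,5-dihydrofuran-3-yl]butyl acetate F6 as a mixture of C5 epimers. Elimination of HBr with Et3N returns to the route at 12.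

Step 5. The oxidant may attack the tetrasubstituted bromo-enyne unit, or oxidation of the aldehyde to the acid may be incomplete under the one-pot conditions. The fallback splits cleavage and oxidation and sets out from 8: ozonolysis of the vinyl group (O3, CH2Cl2/MeOH, −78 °C; Me2S) gives aldehyde 9, now isolated, and Pinnick oxidation (NaClO2, NaH2PO4, 2-methyl-2-butene, t-BuOH/H2O) returns to the route at 10.

Further compounds
F1 | step 3 | 1-(trimethylsilyl)hex-1-yn-3-one | CCCC(=O)C#C[Si](C)(C)C
F2 | step 3 | (3R)-1-(trimethylsilyl)hex-1-yn-3-ol | CCC[C@@H](O)C#C[Si](C)(C)C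
F3 | step 3 | (1Z,3R)-1-bromo-2-ethenyl-1-(trimethylsilyl)hex-1-en-3-ol | CCC[C@@H](O)/C(C=C)=C(\Br)[Si](C)(C)C
F4 | step 3 | (1E,3R)-1-bromo-2-ethenyl-1-iodohex-1-en-3-ol | CCC[C@@H](O)/C(C=C)=C(\Br)I
F5 | step 6 | (1R)-1-[(5Z)-4-bromo-5-(bromomethylidene)-2-oxo-2,5-dihydrofuran-3-yl]butyl acetate | CCC[C@@H](OC(C)=O)C1=C(Br)/C(=C/Br)OC1=O
F6 | step 6 | (1R)-1-[4,5-dibromo-5-(dibromomethyl)-2-oxo-2,5-dihydrofuran-3-yl]butyl acetate | CCC[C@@H](OC(C)=O)C1=C(Br)C(Br)(C(Br)Br)OC1=O
F0 | step 5 | none | none
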